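**Plan**

- Retrosynthesis opens the pyran ring at O1–C2 and C3–C4 in one cut. The arene is left as an ortho-quinone methide (C4=C4a–C8a=O1). C3, C2, the 2-methyl and the CH2–CO–CH=C(CH3)2 arm are exactly the nine carbons of phorone, used as its silyl trienol ether; this match is what makes the key step possible.
- The methide is traced to an ortho-hydroxybenzyl alcohol. Its hydroxymethyl carbon (C4–C4a), free phenol (O–CH3), formyl group (C8–CHO) and ester (O–acyl) are cut in turn back to 3,5-dimethoxybenzyl alcohol and hexadecanoyl chloride.
- Forward: the arene is dressed in four steps (acylation, formylation, chelation-controlled demethylation, ortho-hydroxymethylation) and phorone is silylated in one. The halves are joined last: C3–C4 forms first, then O1–C2 closes the only new ring.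
- Stereochemistry: the single stereocentre, C2 (S), arises in the ring-closing oxa-Michael addition under a chiral phosphoric acid. It is set in the final step and meets no later reagent.

Key step: step 6

Assumption: the sense of induction of the phosphoric acid cannot be predicted with certainty. The (R)-catalyst is written, and its mirror image is to be used if a test run shows that it favours the 2R chroman.

**Step 1**
Reactants: 1 (3,5-dimethoxyphenyl)methanol; 2 hexadecanoyl chloride
Product: 3 (3,5-dimethoxyphenyl)methyl hexadecanoate
Conditions: Et3N, DMAP (cat.), CH2Cl2, 0 °C → rt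
Reagents that add atoms: none
Why: DMAP-catalysed acylation of a primary benzylic alcohol by an acid chloride (nucleophilic acyl substitution) is routine, and the ester also masks the hydroxyl for the formylation that follows.

**Step 2**
Reactants: 3 (3,5-dimethoxyphenyl)methyl hexadecanoate
Product: 5 (2-formyl-3,5-dimethoxyphenyl)methyl hexadecanoate, via iminium chloride 4 (not isolated)
Conditions: POCl3, DMF, 0 → 60 °C; then ice-water, rt
Reagents that add atoms: N,N-dimethylformamide, CN(C)C=O; water, O; phosphoryl chloride, O=P(Cl)(Cl)Cl (supplies only the chloride of intermediate 4)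
Why: Vilsmeier–Haack formylation of a 3,5-dimethoxybenzyl system should go para to one methoxy group and ortho to the other (C2), not to the more hindered position between the two methoxy groups; the benzylic ester, which has no ortho or para donor, should survive the chloroiminium reagent, and water hydrolyses iminium salt 4 to the aldehyde.

**Step 3**
Reactants: 5 (2-formyl-3,5-dimethoxyphenyl)methyl hexadecanoate
Product: 7 (2-formyl-3-hydroxy-5-methoxyphenyl)methyl hexadecanoate, via aryloxydichloroborane 6 (not isolated)
Conditions: BCl3 (1.2 equiv), CH2Cl2, −78 → 0 °C; then H2O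
Reagents that add atoms: boron trichloride, ClB(Cl)Cl (its atoms stay only in intermediate 6; product 7 gains hydrogen only)
Why: In this chelation-controlled ortho-demethylation of an ortho-methoxybenzaldehyde, boron bound to the formyl oxygen cleaves only the methyl ether that can close a six-membered chelate, and the para methoxy group and, at low temperature, the electron-poor benzylic ester should stay intact.

**Step 4**
Reactants: 7 (2-formyl-3-hydroxy-5-methoxyphenyl)methyl hexadecanoate
Product: 9 [2-formyl-3-hydroxy-4-(hydroxymethyl)-5-methoxyphenyl]methyl hexadecanoate, via benzodioxaborin 8 (not isolated)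
Conditions: PhB(OH)2, (CH2O)n, EtCO2H (cat.), toluene, 100 °C, Dean–Stark; then propane-1,3-diol, THF, rt
Reagents that add atoms: formaldehyde (as paraformaldehyde), C=O; phenylboronic acid, OB(O)c1ccccc1 (its atoms stay only in intermediate 8)
Why: In the phenylboronic acid-templated ortho-hydroxymethylation of phenols the aryl boronate delivers formaldehyde to the only free ortho carbon (C4, also activated by the adjacent methoxy group) and traps the product as cyclic boronate 8, which rules out attack at the para position and diarylmethane formation; neutral transesterification with the diol then frees 9 without touching the aldehyde.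

**Step 5**
Reactants: 10 phorone (2,6-dimethylhepta-2,5-dien-4-one)
Product: 11 tert-butyl{[(3Z)-2,6-dimethylhepta-1,3,5-trien-4-yl]oxy}dimethylsilane
Conditions: TBSOTf, Et3N, CH2Cl2, 0 °C → rt
Reagents that add atoms: tert-butyldimethylsilyl trifluoromethanesulfonate, CC(C)(C)[Si](C)(C)OS(=O)(=O)C(F)(F)F
Why: Soft enolisation with a silyl triflate and an amine: phorone has no sp3 alpha-hydrogen, so O-silylation is followed by gamma-deprotonation of a methyl group (vinylogous enolisation); the ketone is symmetrical, so all four methyl groups lead to the same trienol ether, expected mainly as the (Z)-isomer, and this geometry is lost again in step 6.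

**Step 6**
Reactants: 9 [2-formyl-3-hydroxy-4-(hydroxymethyl)-5-methoxyphenyl]methyl hexadecanoate; 11 tert-butyl{[(3Z)-2,6-dimethylhepta-1,3,5-trien-4-yl]oxy}dimethylsilane
Product: 14 [(2S)-8-formyl-5-methoxy-2-methyl-2-(4-methyl-2-oxopent-3-en-1-yl)-3,4-dihydro-2H-chromen-7-yl]methyl hexadecanoate (CNP0228756.1), via ortho-quinone methide 12 (not isolated), via dienone phenol 13 (not isolated)
Conditions: (R)-TRIP (10 mol %), 11 (2 equiv), CH2Cl2, 0 °C → rt, slow addition of 9; neutral work-up
Reagents that add atoms: none
Why: Proposed new method: the phosphoric acid ionises the benzylic alcohol that has ortho-hydroxy and ortho-methoxy groups (the palmitoyloxymethyl group is meta to both donors and cannot form a methide) to ortho-quinone methide 12, and the terminal CH2 of trienol ether 11 adds to its exocyclic CH2 in a vinylogous Mukaiyama–Michael reaction (C3–C4) that restores the phenol, the silyl group passing to the water released in the ionisation so that dienone phenol 13 and the free acid result. The closest known reaction types are chiral phosphoric acid catalysed vinylogous Mukaiyama–Mannich additions of acyclic silyl dienolates with water as silyl acceptor, acid-catalysed additions of enol-type nucleophiles to ortho-quinone methides formed in situ from ortho-hydroxybenzyl alcohols, and bifunctional-catalyst oxa-Michael closures of phenols to chromans; their combination on an unsubstituted methide, ending in a fully substituted C–O centre, has not been shown. The pyran ring closes by 6-exo-trig oxa-Michael addition of the phenol oxygen to the trisubstituted beta-carbon of the new enone in 13 (O1–C2). C2, the only new stereocentre, is set in this closure by the catalyst, whose P=O oxygen holds the phenol O–H while its P–OH activates the dienone carbonyl, so that the 3,3'-aryl groups shield one face of the (E)-enone; if the silylated cation closes before desilylation, the same phosphate acts as its hydrogen-bonded counter-ion. The step needs gamma- over alpha-attack of the dienol ether, secured by the unhindered terminal CH2 against an alpha-carbon flanked by a methyl group and the silyloxy-bearing carbon, and attack at the methide instead of the formyl group, secured by the chelated, donor-conjugated salicylaldehyde carbonyl being a far weaker electrophile. The choice of enone terminus is no issue, since closure on the distal one would need an eight-membered ring, and the stereocentre cannot erode afterwards because this is the last step and no base is used.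

**Compound list**

1 | (3,5-dimethoxyphenyl)methanol | COc1cc(CO)cc(OC)c1 | starting material
2 | hexadecanoyl chloride | CCCCCCCCCCCCCCCC(=O)Cl | starting material
3 | (3,5-dimethoxyphenyl)methyl hexadecanoate | CCCCCCCCCCCCCCCC(=O)OCc1cc(OC)cc(OC)c1 | intermediate
4 | N-{[2-(hexadecanoyloxymethyl)-4,6-dimethoxyphenyl]methylidene}-N-methylmethanaminium chloride | CCCCCCCCCCCCCCCC(=O)OCc1cc(OC)cc(OC)c1C=[N+](C)C.[Cl-] | intermediate (not isolated)
5 | (2-formyl-3,5-dimethoxyphenyl)methyl hexadecanoate | CCCCCCCCCCCCCCCC(=O)OCc1cc(OC)cc(OC)c1C=O | intermediate
6 | [3-(dichloroboranyloxy)-2-formyl-5-methoxyphenyl]methyl hexadecanoate | CCCCCCCCCCCCCCCC(=O)OCc1cc(OC)cc(OB(Cl)Cl)c1C=O | intermediate (not isolated)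
7 | (2-formyl-3-hydroxy-5-methoxyphenyl)methyl hexadecanoate | CCCCCCCCCCCCCCCC(=O)OCc1cc(OC)cc(O)c1C=O | intermediate
8 | (8-formyl-5-methoxy-2-phenyl-4H-1,3,2-benzodioxaborinin-7-yl)methyl hexadecanoate | CCCCCCCCCCCCCCCC(=O)OCc1cc(OC)c2COB(c3ccccc3)Oc2c1C=O | intermediate (not isolated)
9 | [2-formyl-3-hydroxy-4-(hydroxymethyl)-5-methoxyphenyl]methyl hexadecanoate | CCCCCCCCCCCCCCCC(=O)OCc1cc(OC)c(CO)c(O)c1C=O | intermediate
10 | phorone (2,6-dimethylhepta-2,5-dien-4-one) | CC(C)=CC(=O)C=C(C)C | starting material
11 | tert-butyl{[(3Z)-2,6-dimethylhepta-1,3,5-trien-4-yl]oxy}dimethylsilane | C=C(C)/C=C(\O[Si](C)(C)C(C)(C)C)C=C(C)C | intermediate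
12 | (2-formyl-5-methoxy-4-methylidene-3-oxocyclohexa-1,5-dien-1-yl)methyl hexadecanoate | CCCCCCCCCCCCCCCC(=O)OCC1=C(C=O)C(=O)C(=C)C(OC)=C1 | intermediate (not isolated)
13 | {4-[(3E)-3,7-dimethyl-5-oxoocta-3,6-dien-1-yl]-2-formyl-3-hydroxy-5-methoxyphenyl}methyl hexadecanoate | CCCCCCCCCCCCCCCC(=O)OCc1cc(OC)c(CC/C(C)=C/C(=O)C=C(C)C)c(O)c1C=O | intermediate (not isolated)
14 | [(2S)-8-formyl-5-methoxy-2-methyl-2-(4-methyl-2-oxopent-3-en-1-yl)-3,4-dihydro-2H-chromen-7-yl]methyl hexadecanoate | CCCCCCCCCCCCCCCC(=O)OCc1cc(OC)c2c(c1C=O)O[C@](C)(CC(=O)C=C(C)C)CC2 | target

**Step count and risks**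

Total: 6 steps. Longest linear sequence: 5 steps (steps 1, 2, 3, 4 and 6); step 5 is a one-step side branch.

Steps most likely to fail:

1. Step 6 (proposed new method). What may go wrong: poor facial selectivity in the oxa-Michael closure, including closure of the silylated cation outside catalyst control; hydrolysis of the dienol ether before the C–C bond forms; alpha-attack; oligomerisation of the methide; slow closure by the hydrogen-bonded, weakly nucleophilic phenol. Fallback (sets out from 9 and 11, returns at 14): the two components are heated without acid in toluene at about 100–110 °C, so that 9 loses water thermally and methide 12 is trapped by the isopropenyl terminus of 11 in an inverse-demand hetero-Diels–Alder reaction. This is a known way from ortho-hydroxybenzyl alcohols and 1,1-disubstituted electron-rich alkenes to 2,2-disubstituted chromans. It should give racemic {2-[2-(tert-butyldimethylsilyloxy)-4-methylpenta-1,3-dien-1-yl]-8-formyl-5-methoxy-2-methyl-3,4-dihydro-2H-chromen-7-yl}methyl hexadecanoate F1. Its enol ether is hydrolysed with dilute aqueous acid in THF to racemic [8-formyl-5-methoxy-2-methyl-2-(4-methyl-2-oxopent-3-en-1-yl)-3,4-dihydro-2H-chromen-7-yl]methyl hexadecanoate F2. Preparative chromatography on a chiral stationary phase then separates the (2S)-enantiomer 14 from its antipode.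

2. Step 4. What may go wrong: sluggish substitution on a phenol that is hydrogen-bonded to, and deactivated by, the formyl group, and premature ionisation of the acid-labile diol during deboronation or purification. Fallback (sets out from 7, returns at 9): the ortho carbon is delivered by a sigmatropic shift instead of an electrophilic substitution. Phenol 7 is treated with chlorodimethylsulfonium chloride (from N-chlorosuccinimide and dimethyl sulfide, CH2Cl2, −40 °C) and then triethylamine. The aryloxysulfonium ylide rearranges by a [2,3]-shift to the only free ortho position to give {2-formyl-3-hydroxy-5-methoxy-4-[(methylsulfanyl)methyl]phenyl}methyl hexadecanoate F3. S-Methylation with iodomethane gives {[3-formyl-4-(hexadecanoyloxymethyl)-2-hydroxy-6-methoxyphenyl]methyl}dimethylsulfonium iodide F4. In aqueous THF with NaHCO3 this loses dimethyl sulfide to methide 12, which is hydrated to diol 9.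

3. Step 3. What may go wrong: cleavage of the benzylic ester C–O bond by the boron halide in competition with demethylation. Fallback (sets out from 1, returns at 7): the ester is introduced only after the Lewis-acid step. Alcohol 1 and thionyl chloride give 1-(chloromethyl)-3,5-dimethoxybenzene F5. Vilsmeier–Haack formylation gives 2-(chloromethyl)-4,6-dimethoxybenzaldehyde F6. BCl3, to which a benzylic chloride is inert, gives 2-(chloromethyl)-6-hydroxy-4-methoxybenzaldehyde F7. Displacement of the chloride with sodium hexadecanoate (DMF, Bu4NI cat.) gives 7; the carboxylate is too weak a base to deprotonate the chelated phenol.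

**Further compounds**

F1 | step 6 | {2-[2-(tert-butyldimethylsilyloxy)-4-methylpenta-1,3-dien-1-yl]-8-formyl-5-methoxy-2-methyl-3,4-dihydro-2H-chromen-7-yl}methyl hexadecanoate (racemic) | CCCCCCCCCCCCCCCC(=O)OCc1cc(OC)c2c(c1C=O)OC(C)(C=C(O[Si](C)(C)C(C)(C)C)C=C(C)C)CC2
F2 | step 6 | rac-[8-formyl-5-methoxy-2-methyl-2-(4-methyl-2-oxopent-3-en-1-yl)-3,4-dihydro-2H-chromen-7-yl]methyl hexadecanoate | CCCCCCCCCCCCCCCC(=O)OCc1cc(OC)c2c(c1C=O)OC(C)(CC(=O)C=C(C)C)CC2
F3 | step 4 | {2-formyl-3-hydroxy-5-methoxy-4-[(methylsulfanyl)methyl]phenyl}methyl hexadecanoate | CCCCCCCCCCCCCCCC(=O)OCc1cc(OC)c(CSC)c(O)c1C=O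
F4 | step 4 | {[3-formyl-4-(hexadecanoyloxymethyl)-2-hydroxy-6-methoxyphenyl]methyl}dimethylsulfonium iodide | CCCCCCCCCCCCCCCC(=O)OCc1cc(OC)c(C[S+](C)C)c(O)c1C=O.[I-]
F5 | step 3 | 1-(chloromethyl)-3,5-dimethoxybenzene | COc1cc(CCl)cc(OC)c1
F6 | step 3 | 2-(chloromethyl)-4,6-dimethoxybenzaldehyde | COc1cc(CCl)c(C=O)c(OC)c1
F7 | step 3 | 2-(chloromethyl)-6-hydroxy-4-methoxybenzaldehyde | COc1cc(O)c(C=O)c(CCl)c1
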